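The γ-lactone is read as a ring-expanded cyclobutanone: spiro carbon C13 of the 9,13-epoxy (tetrahydrofuran) ring carries two CH2 arms, C14 and C16, so the ring C13–C14–C15(=O)–O–C16 is the Baeyer–Villiger product of a 3-alkoxycyclobutanone. The key step is the [2+2] cycloaddition of dichloroketene to the exocyclic enol ether C13=CH2 of the spiro-tetrahydrofuran, which closes the four-membered ring by forming C13–C16 (and C14–C15) in one operation. It exploits the local pseudo-symmetry at C13, which the decalin cannot differentiate: C13 is set afterwards by catalyst-controlled oxygen insertion. C5/C10 come from sclareol; C8/C9 from a hydroxyl-directed epoxidation and trans-diaxial opening.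

Key step: step 10

Remark: ring positions follow labdane numbering; the side chain is numbered as in the target (C11, C12, spiro C13, C14 = CH2C=O, C15 = C=O, C16 = OCH2). The two CH2 arms on C13 of cyclobutanone 13 are constitutionally identical, so C13 carries no configuration between steps 11 and 12.

Step 1
Reactants: 1 (−)-sclareol, (13R)-labd-14-ene-8α,13-diol
Product: 2 8α-hydroxy-14,15-dinorlabdan-13-one (methyl ketone)
Conditions: OsO4 (cat.), NaIO4, THF/H2O, rt
Reagents that add atoms: none
Why: Lemieux–Johnson oxidation: dihydroxylation of the vinyl group and periodate cleavage of the resulting 13,14,15-triol (C14–C15, then the α-hydroxy aldehyde C13–C14) should degrade the allylic tertiary carbinol to the methyl ketone, whose oxygen is the former 13-OH; the isolated 8α-OH has no vicinal oxygen and should survive, and no stereocentre is created.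

Step 2
Reactants: 2 8α-hydroxy-14,15-dinorlabdan-13-one
Product: 3 14,15-dinorlabd-8(9)-en-13-one
Conditions: PPh3, I2, CH2Cl2, rt
Reagents that add atoms: none
Why: Phosphine–iodine dehydration of the tertiary alcohol (oxyphosphonium, E1) under HI-equilibrating conditions should end at the tetrasubstituted Δ8(9) alkene, the most stable regioisomer (Zaitsev), which removes the C8 and C9 stereocentres that are rebuilt later.

Step 3
Reactants: 3 14,15-dinorlabd-8(9)-en-13-one
Product: 5 enyne (Δ8(9)-alkene with a but-3-yn-1-yl chain on C9), via enol phosphate 4 (not isolated)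
Conditions: LDA, THF, −78 °C; ClP(O)(OEt)2; then LDA (2.5 equiv), −78 °C → rt; H2O
Reagents that add atoms: diethyl chlorophosphate, CCOP(Cl)(=O)OCC (its atoms are held in 4 only)
Why: Ketone-to-alkyne conversion through the enol phosphate: kinetic deprotonation at the methyl group, O-phosphorylation and base-induced β-elimination should give the terminal alkyne without touching the tetrasubstituted alkene.

Step 4
Reactants: 5 enyne
Product: 6 7-oxo enyne (Δ8-en-7-one with the but-3-ynyl chain on C9)
Conditions: CrO3, 3,5-dimethylpyrazole, CH2Cl2, −20 °C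
Reagents that add atoms: chromium trioxide, O=[Cr](=O)=O
Why: Chromium(VI)–pyrazole allylic oxidation should attack C7, the only ring methylene allylic to the Δ8 alkene, and give the conjugated tetrasubstituted enone; the exocyclic C11 methylene is neopentylic and the alkyne should be inert.

Step 5
Reactants: 6 7-oxo enyne
Product: 7 7β-hydroxy enyne (allylic alcohol)
Conditions: NaBH4, CeCl3·7H2O, MeOH, −20 °C
Reagents that add atoms: none
Why: Luche 1,2-reduction: hydride should add to C7 from the α face, anti to the angular C10 methyl that shields the β face, so the new stereocentre carries a 7β (pseudo-equatorial) hydroxyl.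

Step 6
Reactants: 7 7β-hydroxy enyne
Product: 8 8β,9β-epoxy-7β-ol (but-3-ynyl chain on C9)
Conditions: VO(acac)2 (cat.), t-BuOOH, CH2Cl2, 0 °C → rt
Reagents that add atoms: tert-butyl hydroperoxide, CC(C)(C)OO
Why: Vanadium-catalysed hydroxyl-directed epoxidation: the vanadium alkoxide–peroxo complex bound to the 7β-oxygen should deliver oxygen to the β face of the tetrasubstituted alkene, overriding its steric α preference and setting C8 (final) and C9 (to be inverted); the alkyne should not react.

Step 7
Reactants: 8 8β,9β-epoxy-7β-ol
Product: 9 8β,9β-epoxy-7-one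
Conditions: Dess–Martin periodinane, CH2Cl2, rt
Reagents that add atoms: none
Why: Dess–Martin oxidation of the secondary alcohol under near-neutral conditions should restore the C7 ketone without opening the epoxide.

Step 8
Reactants: 9 8β,9β-epoxy-7-one
Product: 10 8β,9α-dihydroxy-7-one (but-3-ynyl chain on C9)
Conditions: HClO4 (cat.), THF/H2O, 0 °C → rt
Reagents that add atoms: water, O
Why: Acid-catalysed hydrolysis of the α,β-epoxy ketone: water should attack the tertiary C9, the carbon remote from the carbonyl, anti to the protonated β-oxygen (α face, inversion), which is also the trans-diaxial (Fürst–Plattner) mode, giving 9α-OH while C8 keeps its 8β-oxygen.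

Step 9
Reactants: 10 8β,9α-dihydroxy-7-one
Product: 11 spiro enol ether (9α,13-epoxy ring with exocyclic C13=CH2, 8β-hydroxy, 7-one)
Conditions: AuCl (cat.), K2CO3 (cat.), MeCN, rt
Reagents that add atoms: none
Why: Gold-catalysed 5-exo-dig hydroalkoxylation (cycloisomerisation of a 4-alkyn-1-ol): addition of the 9α-hydroxyl across the activated alkyne should give the exocyclic enol ether kinetically, 5-exo closure by 9-OH being faster than 6-exo closure by 8-OH; C9 is untouched.

Step 10
Reactants: 11 spiro enol ether
Product: 12 spiro 2,2-dichlorocyclobutanone (CCl2 = C16 on C13, C15 carbonyl between C16 and C14H2; both C13 epimers)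
Conditions: Cl3CCOCl, Zn–Cu, Et2O/DME, 0 °C → rt
Reagents that add atoms: trichloroacetyl chloride, ClC(Cl)(Cl)C(Cl)=O
Why: Zinc reduction of trichloroacetyl chloride gives dichloroketene, which should add to the electron-rich 1,1-disubstituted enol ether C13=CH2 in an asynchronous [2+2] cycloaddition: the ketene carbonyl carbon (C15) bonds to the nucleophilic exocyclic CH2 (C14) and the CCl2 terminus (C16) to the oxygen-bearing C13, as the polarisation of the enol ether dictates. The closest known reaction type is the dichloroketene–enol ether cycloaddition to 3-alkoxy-2,2-dichlorocyclobutanones. The four-membered ring is closed in cycloaddition mode by the two bonds C13–C16 and C14–C15. C13 becomes a stereocentre in 12 without control (both spiro epimers are expected, because the C8 and C10 flanks of the tetrahydrofuran are nearly mirror images), which is harmless since step 11 makes the two CH2 arms identical and step 12 sets C13. The step needs only regio- and chemoselectivity: the hindered axial tertiary 8-OH (syn-axial to the C10 methyl) and the α-quaternary C7 ketone should be far less reactive towards the ketene than the enol ether, and DME is there to sequester zinc chloride.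

Step 11
Reactants: 12 spiro 2,2-dichlorocyclobutanone
Product: 13 spiro cyclobutanone (C13 bearing CH2–C(=O)–CH2, 9α,13-epoxy, 8β-hydroxy, 7-one)
Conditions: Zn, AcOH, TMEDA, EtOH, 0 °C → rt
Reagents that add atoms: none
Why: Zinc reduction of the α,α-dichloroketone (zinc enolates protonated by acetic acid) should remove both chlorines, so the two CH2 arms on C13 become identical, both epimers of 12 converge on one cyclobutanone and C13 ceases to be a stereocentre.

Step 12
Reactants: 13 spiro cyclobutanone
Product: 14 (5S,8R,9S,10S,13S)-9α,13-epoxy-8β-hydroxy-7-oxolabdan-15,16-olide (target)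
Conditions: chiral 3,3'-diaryl-BINOL-type phosphoric acid (cat., antipode chosen for 13S), 30% aq. H2O2, CHCl3, −40 °C
Reagents that add atoms: hydrogen peroxide, OO
Why: Catalyst-controlled Baeyer–Villiger desymmetrisation: the chiral phosphoric acid should organise peroxide addition and the Criegee rearrangement so that only the CH2 on the C10 side of the tetrahydrofuran migrates to oxygen, which sets C13 as S; the strained cyclobutanone should react far faster than the hindered C7 cyclohexanone, and because the decalin exerts almost no bias the catalyst antipode that gives 13S is simply selected.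

Compound list
1 | (−)-sclareol, (13R)-labd-14-ene-8α,13-diol | CC1(C)CCC[C@@]2(C)[C@H]1CC[C@@](C)(O)[C@@H]2CC[C@@](C)(O)C=C | starting material
2 | 8α-hydroxy-14,15-dinorlabdan-13-one | CC1(C)CCC[C@@]2(C)[C@H]1CC[C@@](C)(O)[C@@H]2CCC(C)=O | intermediate
3 | 14,15-dinorlabd-8(9)-en-13-one | CC1(C)CCC[C@@]2(C)[C@H]1CCC(C)=C2CCC(C)=O | intermediate
4 | enol phosphate (diethyl phosphate of the methyl-side enol of 3) | CC1(C)CCC[C@@]2(C)[C@H]1CCC(C)=C2CCC(=C)OP(=O)(OCC)OCC | intermediate
5 | enyne (Δ8(9)-alkene, but-3-yn-1-yl chain on C9) | CC1(C)CCC[C@@]2(C)[C@H]1CCC(C)=C2CCC#C | intermediate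
6 | 7-oxo enyne (Δ8-en-7-one) | CC1(C)CCC[C@@]2(C)[C@H]1CC(=O)C(C)=C2CCC#C | intermediate
7 | 7β-hydroxy enyne | CC1(C)CCC[C@@]2(C)[C@H]1C[C@H](O)C(C)=C2CCC#C | intermediate
8 | 8β,9β-epoxy-7β-ol | CC1(C)CCC[C@@]2(C)[C@H]1C[C@H](O)[C@]3(C)O[C@]23CCC#C | intermediate
9 | 8β,9β-epoxy-7-one | CC1(C)CCC[C@@]2(C)[C@H]1CC(=O)[C@]3(C)O[C@]23CCC#C | intermediate
10 | 8β,9α-dihydroxy-7-one (but-3-ynyl chain on C9) | CC1(C)CCC[C@@]2(C)[C@H]1CC(=O)[C@](C)(O)[C@]2(O)CCC#C | intermediate
11 | spiro enol ether (9α,13-epoxy, C13=CH2, 8β-hydroxy, 7-one) | CC1(C)CCC[C@@]2(C)[C@H]1CC(=O)[C@](C)(O)[C@]21CCC(=C)O1 | intermediate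
12 | spiro 2,2-dichlorocyclobutanone (both C13 epimers) | CC1(C)CCC[C@@]2(C)[C@H]1CC(=O)[C@](C)(O)[C@]21CCC2(CC(=O)C2(Cl)Cl)O1 | intermediate
13 | spiro cyclobutanone | CC1(C)CCC[C@@]2(C)[C@H]1CC(=O)[C@](C)(O)[C@]21CCC2(CC(=O)C2)O1 | intermediate
14 | (5S,8R,9S,10S,13S)-9α,13-epoxy-8β-hydroxy-7-oxolabdan-15,16-olide | CC1(C)CCC[C@@]2(C)[C@H]1CC(=O)[C@](C)(O)[C@]21CC[C@]2(COC(=O)C2)O1 | target

Total step count: 12. Longest linear sequence: 12 (fully linear from sclareol).

Steps most likely to fail

Step 12. The catalyst may not control which of the two diastereotopic CH2 groups migrates (poor group selectivity), because the substrate is large and carries a hydroxyl and a ketone that can also bind the acid. Fallback, from 13 back to 14: the cyclobutanone is ring-expanded without a chiral catalyst (H2O2 in trifluoroethanol), which should give 14 together with the 13-epimeric lactone F1, and the two are separated by chromatography. The 13-epimeric lactone F1 is then recycled with a catalytic amine base (DBU): retro-oxa-Michael elimination opens the β-alkoxy lactone to the 9α-hydroxy butenolide F2, which should re-close by oxa-Michael addition to a mixture of 14 and F1. Control thus shifts from kinetic catalyst control to separation with thermodynamic recycling.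

Step 10. The free tertiary hydroxyl may be acylated by the ketene or the acid chloride, and zinc chloride may isomerise the exocyclic enol ether into the ring or open the 3-alkoxycyclobutanone adduct. Fallback, from 10 back to 13, avoiding the enol ether: both tertiary hydroxyls of 10 are silylated with N-(trimethylsilyl)imidazole to the bis(trimethylsilyl) ether F3. Dichloroketene is then added to the terminal alkyne instead, which should give the 4,4-dichlorocyclobutenone F4 with the same C13–C16 bond. Zinc/acetic acid removes the chlorines and the acidic work-up the silyl groups, giving the cyclobutenone diol F5. Base-catalysed 5-exo oxa-Michael addition of the 9α-hydroxyl to C13 of the cyclobutenone then closes the tetrahydrofuran and returns to 13.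

Step 8. Acid may trigger a 1,2-acyl or alkyl shift (semipinacol-type rearrangement) of the tetrasubstituted epoxy ketone in competition with hydration. Fallback, from 8 back to 11, with the ketone restored last: aqueous acid opens the epoxy alcohol at C9 (remote from the hydroxyl-bearing C7, trans-diaxial) to the 7β,8β,9α-triol F6. Gold-catalysed 5-exo-dig cyclisation gives the enol ether diol F7. The secondary 7-hydroxyl is then oxidised under non-acidic conditions (SO3·pyridine, DMSO, Et3N) to return to 11.

Further compounds
F1 | step 12 | 13-epimer of 14, (13R)-9α,13-epoxy-8β-hydroxy-7-oxolabdan-15,16-olide | CC1(C)CCC[C@@]2(C)[C@H]1CC(=O)[C@](C)(O)[C@]21CC[C@@]2(COC(=O)C2)O1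
F2 | step 12 | 8β,9α-dihydroxy-7-oxolabd-13-en-15,16-olide (9α-hydroxy butenolide) | CC1(C)CCC[C@@]2(C)[C@H]1CC(=O)[C@](C)(O)[C@]2(O)CCC1=CC(=O)OC1
F3 | step 10 | 8β,9α-bis(trimethylsilyl) ether of 10 | CC1(C)CCC[C@@]2(C)[C@H]1CC(=O)[C@](C)(O[Si](C)(C)C)[C@]2(O[Si](C)(C)C)CCC#C
F4 | step 10 | bis(trimethylsilyl) ether carrying a 4,4-dichloro-3-oxocyclobut-1-enyl group at C13 | CC1(C)CCC[C@@]2(C)[C@H]1CC(=O)[C@](C)(O[Si](C)(C)C)[C@]2(O[Si](C)(C)C)CCC1=CC(=O)C1(Cl)Cl
F5 | step 10 | 8β,9α-dihydroxy-7-one carrying a 3-oxocyclobut-1-enyl group at C13 (cyclobutenone diol) | CC1(C)CCC[C@@]2(C)[C@H]1CC(=O)[C@](C)(O)[C@]2(O)CCC1=CC(=O)C1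
F6 | step 8 | 7β,8β,9α-triol (but-3-ynyl chain on C9) | CC1(C)CCC[C@@]2(C)[C@H]1C[C@H](O)[C@](C)(O)[C@]2(O)CCC#C
F7 | step 8 | spiro enol ether 7β,8β-diol (9α,13-epoxy, C13=CH2) | CC1(C)CCC[C@@]2(C)[C@H]1C[C@H](O)[C@](C)(O)[C@]21CCC(=C)O1
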